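Percent of the substrate charged is the unit here, so what stands in the flask adds up to 100, and whatever is read as neither substrate nor target is an unseen remainder.

| flask | substrate | gas | temperature | remark | time |
|---|---|---|---|---|---|
| violet | 0.20 M | 85 mM (held) | 25 °C | the very flask that is asked about, followed so far |  |
| grey | 0.20 M | 85 mM (held) | 20 °C | run made earlier |  |
| flask | 0.20 M | 85 mM (held) | 25 °C |  | 10 min |
- violet (time / min: target / %, substrate / %): 0.500: 19, 71; 1.50: 30, 54; 3.00: 30, 50; 4.00: 29, 49; 6.00: 28, 50
- grey (time / min: target / %, substrate / %): 0.500: 23, 75; 1.50: 28, 53; 3.00: 34, 46; 4.00: 31, 49; 6.00: 33, 46

(standard deviation of a reading: 1.5 percentage points)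
- target taken out counts as made
- the numbers in the tables scatter by 1.5 percentage points (one standard deviation)
- at the start none of the gas is in solution
- additions bring no volume worth counting
- dusk: at 10 min add substrate, 50.0% of the amount charged, then wait 5.0 min
- autumn: at 10 min take out 90% of the target then present, then wait 5.0 min
- dawn: change nothing and wait 5.0 min more
- winter: at 10 min raise the temperature by 25 K, then wait 5.0 min
- target, in percent of the substrate first charged, at 10 min
- the remedy with the largest gain of target, or "none" below 2 percentage points (dusk / autumn / dawn / winter / none)
- target present, with what was taken out counted in, in percent of the substrate first charged, after autumn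
- target present, with what was taken out counted in, in percent of the substrate first charged, after winter

Must the curve be followed? No: in the violet run target stands at 30% by 1.50 min and at 28% at 6.00 min, so I replace it by a mean.

Which mean? The plateau share, the part of the charge standing as target once the violet readings stop moving (thermodynamic control, in the usual term), taken from 3.00 min on: 29.0%.

What error does that make? The mean scatters by 0.87 percentage points, and the sag of 2 points within it sits on a scatter of 1.5 points per reading, so I don't read a fall. At 10 min I commit to 29.0%.

Is it a balance or a stall? That is the weak spot. In the violet run substrate still stands at 50%, so it has not run out, and the grey run levels off at 32.7%, higher than the violet run. I assume a balance; the readings don't prove it. Then, with gas held, what remains divides again in the same share, and the wait of 5.0 min is longer than the 1.50 min by which the violet target had risen.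

And autumn? It takes out 26.1%, the rest divides by the share, and the total is 47.5%, a gain of 19 points. Dusk gains less, 14 points. Dawn I expect to change nothing, and winter I expect to lose, as the warmer violet run stands lower than the grey run.

The forecast says 28%, autumn, 46% after autumn and 17% after winter, reading “a reversible network that reaches equilibrium within a few minutes”. My 29.0% and 47.5% differ from its 28% and 46%; the choice is the same.

The flask gives 29.5% at 10 min, and autumn gains 19 points, more than dusk's 15 points. These equations run in it:

    target ⇌ isomer of the product (K = 0.704, k = 0.0517 s⁻¹, Ea = 78.0 kJ mol⁻¹, ΔH = 16.0 kJ mol⁻¹)
    gas ⇌ partner, rate k2*(csat - [partner]) (kL = 0.165 s⁻¹)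
    substrate + partner ⇌ target (K = 6.98 M⁻¹, k = 0.288 M⁻¹ s⁻¹, Ea = 38.0 kJ mol⁻¹, ΔH = −22.0 kJ mol⁻¹)
    (constants at 25 °C)

The remainder is isomer of the product, 20.8% at 10.0 min, and its exchange with target, by this step alone, has a relaxation half-life of 0.0923 min, far shorter than 10 min. Autumn, reckoned from 29.0%, stood at 47.5%; the flask gives 48.2%. The repeat at 50 °C stands at 18.2% at 10 min, and winter, which goes to that temperature, ends at 18.2%.

(All runs are calculated for an exercise; scatter was added.)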